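**Retrosynthetic overview**
- Target ⇐ desilylation and Myers reductive transposition of a ring A primary allylic alcohol (gives the exocyclic methylene); ring B hydroxy ketone ⇐ face-selective dihydroxylation and oxidation of a ring B allylic chloride.
- cis-Bromohydrin ⇐ i-Bu2AlH reduction of an α'-bromo enone (bromide set under thermodynamic control); enone ⇐ Stork–Danheiser transposition of a dimedone vinylogous ester with an alkoxymethyl-lithium reagent.
- Ring B alkene ⇐ alkenyl triflate (Stille hydroxymethylation) ⇐ chiral lithium amide deprotonation of an achiral spiro diketone, which sets the spiro centre.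
- Spiro core ⇐ hydrogenation of a spiro enone ⇐ aldol closure ⇐ intermolecular Michael addition of the formylated dimedone vinylogous ester to methyl vinyl ketone (the fragment-joining C–C bond).
- Ring order: ring A comes intact from dimedone; ring B is built second by Michael addition and aldol condensation.

Assumption: the chiral lithium amide is taken to deprotonate the achiral spiro diketone with the sense known for 4-tert-butylcyclohexanone, which calls for the (S,S)-amide; if the sense is reversed, the (R,R)-amide is used with no other change.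

Locants: all spiro compounds are numbered as in the target (ring A = C1–C5, spiro carbon C6, ring B = C7–C11).

**Step 1**
Reactants: 1 dimedone (5,5-dimethylcyclohexane-1,3-dione); 2 2-methylpropan-1-ol
Product: 3 3-isobutoxy-5,5-dimethylcyclohex-2-en-1-one
Conditions: TsOH·H2O (cat.), toluene, reflux, Dean–Stark
Reagents that add atoms: 2-methylpropan-1-ol (2), CC(C)CO
Why: Acid-catalysed enol etherification of the cyclic 1,3-dione with azeotropic removal of water gives the vinylogous ester, which blocks C2 and directs later enolisation to the carbon next to the gem-dimethyl group; no stereocentre.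

**Step 2**
Reactants: 3 3-isobutoxy-5,5-dimethylcyclohex-2-en-1-one; 4 ethyl formate
Product: 6 4-isobutoxy-6,6-dimethyl-2-oxocyclohex-3-ene-1-carbaldehyde (mainly as its hydroxymethylene enol), via lithium dienolate 5 (not isolated)
Conditions: LiN(i-Pr)2, THF, −78 °C; HCO2Et, −78 → 0 °C; 1 M HCl
Reagents that add atoms: ethyl formate (4), CCOC=O
Why: Kinetic deprotonation occurs at the alpha-prime carbon and the enolate undergoes a crossed Claisen condensation with the non-enolisable formate to give an enolised beta-keto aldehyde, so no stereocentre is set.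

**Step 3**
Reactants: 6 4-isobutoxy-6,6-dimethyl-2-oxocyclohex-3-ene-1-carbaldehyde; 7 methyl vinyl ketone
Product: 8 rac-4-isobutoxy-6,6-dimethyl-2-oxo-1-(3-oxobutyl)cyclohex-3-ene-1-carbaldehyde
Conditions: Et3N (0.2 equiv), CH2Cl2, 23 °C
Reagents that add atoms: methyl vinyl ketone (7), CC(=O)C=C
Why: Amine-catalysed Michael addition of the acidic beta-keto aldehyde to the unhindered enone terminus joins the two fragments and creates the quaternary future spiro carbon, racemic here, which is harmless because step 5 makes this carbon non-stereogenic.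

**Step 4**
Reactants: 8 rac-4-isobutoxy-6,6-dimethyl-2-oxo-1-(3-oxobutyl)cyclohex-3-ene-1-carbaldehyde
Product: 9 rac-3-isobutoxy-5,5-dimethylspiro[5.5]undeca-2,7-diene-1,9-dione
Conditions: pyrrolidine (0.3 equiv), AcOH (0.3 equiv), toluene, 80 °C
Reagents that add atoms: none
Why: Intramolecular aldol condensation (Robinson-type spiroannulation) of the methyl ketone, through its enamine, onto the non-enolisable aldehyde closes ring B, and the buffered amine conditions avoid retro-Claisen loss of the formyl group.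

**Step 5**
Reactants: 9 rac-3-isobutoxy-5,5-dimethylspiro[5.5]undeca-2,7-diene-1,9-dione
Product: 10 3-isobutoxy-5,5-dimethylspiro[5.5]undec-2-ene-1,9-dione
Conditions: H2 (1 atm), 5% Pd/C, EtOAc, 23 °C
Reagents that add atoms: none
Why: Heterogeneous hydrogenation saturates the simple enone double bond faster than the electron-rich vinylogous-ester double bond, and the product is achiral because the spiro carbon now carries two identical CH2CH2 arms.

**Step 6**
Reactants: 10 3-isobutoxy-5,5-dimethylspiro[5.5]undec-2-ene-1,9-dione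
Product: 12 (6S)-3-isobutoxy-5,5-dimethyl-1-oxospiro[5.5]undeca-2,9-dien-9-yl trifluoromethanesulfonate, via lithium enolate 11 (not isolated)
Conditions: (S,S)-[PhCH(Me)]2NH, n-BuLi, LiCl, THF, −78 °C; then PhNTf2, −78 → 0 °C
Reagents that add atoms: N-phenylbis(trifluoromethanesulfonimide), O=S(=O)(N(c1ccccc1)S(=O)(=O)C(F)(F)F)C(F)(F)F
Why: Simpkins–Koga desymmetrisation: the chiral lithium amide removes one of the two mirror-related axial alpha protons of the locked ring B chair (CMe2 branch equatorial), which fixes the spiro carbon as 6S (typically 85–90% ee, to be upgraded by recrystallisation downstream), and the enolate is trapped as its triflate.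

**Step 7**
Reactants: 12 (6S)-3-isobutoxy-5,5-dimethyl-1-oxospiro[5.5]undeca-2,9-dien-9-yl trifluoromethanesulfonate; 13 (tributylstannyl)methanol
Product: 14 (6S)-9-(hydroxymethyl)-3-isobutoxy-5,5-dimethylspiro[5.5]undeca-2,9-dien-1-one
Conditions: Pd(PPh3)4 (5 mol%), LiCl, 1,4-dioxane, 95 °C
Reagents that add atoms: (tributylstannyl)methanol (13), CCCC[Sn](CCCC)(CCCC)CO
Why: Stille (Kosugi–Migita) coupling of the alkenyl triflate with the hydroxymethylstannane installs the C9 carbon as an allylic alcohol without touching the stereocentre.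

**Step 8**
Reactants: 13 (tributylstannyl)methanol; 15 4-methoxybenzyl chloride
Product: 16 tributyl{[(4-methoxybenzyl)oxy]methyl}stannane
Conditions: NaH, Bu4NI (cat.), THF/DMF, 0 → 23 °C
Reagents that add atoms: 4-methoxybenzyl chloride (15), COc1ccc(CCl)cc1
Why: Williamson etherification of the stannyl alcohol gives the protected hydroxymethyl-anion precursor needed in step 9.

**Step 9**
Reactants: 14 (6S)-9-(hydroxymethyl)-3-isobutoxy-5,5-dimethylspiro[5.5]undeca-2,9-dien-1-one; 16 tributyl{[(4-methoxybenzyl)oxy]methyl}stannane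
Product: 18 (6S)-9-(hydroxymethyl)-1-{[(4-methoxybenzyl)oxy]methyl}-5,5-dimethylspiro[5.5]undeca-1,9-dien-3-one, via tertiary carbinol adduct 17 (not isolated)
Conditions: 16 (3 equiv), n-BuLi (2.9 equiv), THF, −78 °C; CeCl3; then 14, −78 → 0 °C; then 1 M HCl, THF, 0 °C
Reagents that add atoms: tributyl{[(4-methoxybenzyl)oxy]methyl}stannane (16), CCCC[Sn](CCCC)(CCCC)COCc1ccc(OC)cc1
Why: Tin–lithium exchange gives the alkoxymethyl organometallic (one equivalent is spent on the free hydroxyl), which adds 1,2 to the hindered vinylogous-ester carbonyl, and acid then effects the Stork–Danheiser hydrolysis–dehydration to the transposed enone with the spiro centre untouched.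

**Step 10**
Reactants: 18 (6S)-9-(hydroxymethyl)-1-{[(4-methoxybenzyl)oxy]methyl}-5,5-dimethylspiro[5.5]undeca-1,9-dien-3-one
Product: 20 (6S)-9-(chloromethyl)-1-{[(4-methoxybenzyl)oxy]methyl}-5,5-dimethylspiro[5.5]undeca-1,9-dien-3-one, via allylic mesylate 19 (not isolated)
Conditions: MsCl, 2,4,6-collidine, LiCl, DMF, 0 °C
Reagents that add atoms: lithium chloride, [Li+].[Cl-]
Why: Collington–Meyers chlorination: in situ mesylation of the primary allylic alcohol and SN2 displacement by chloride give the allylic chloride without allylic transposition.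

**Step 11**
Reactants: 20 (6S)-9-(chloromethyl)-1-{[(4-methoxybenzyl)oxy]methyl}-5,5-dimethylspiro[5.5]undeca-1,9-dien-3-one
Product: 22 (4R,6R)-4-bromo-9-(chloromethyl)-1-{[(4-methoxybenzyl)oxy]methyl}-5,5-dimethylspiro[5.5]undeca-1,9-dien-3-one, via lithium dienolate 21 (not isolated)
Conditions: LiN(i-Pr)2, THF, −78 °C; NBS, −78 °C; then i-Pr2NEt (0.2 equiv), CH2Cl2, 23 °C
Reagents that add atoms: N-bromosuccinimide, O=C1CCC(=O)N1Br
Why: Kinetic alpha-prime deprotonation (as with isophorone) and bromination of the cross-conjugated enolate give the alpha-bromo ketone, whose epimerisable C4 centre should settle under amine equilibration with bromine equatorial in the ring A half-chair that places C11 (the arm leading to sp2 C10, which crowds the C1 substituent less than the C8 methylene) pseudo-equatorial, making bromine cis to C11 (4R).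

**Step 12**
Reactants: 22 (4R,6R)-4-bromo-9-(chloromethyl)-1-{[(4-methoxybenzyl)oxy]methyl}-5,5-dimethylspiro[5.5]undeca-1,9-dien-3-one
Product: 23 (3S,4R,6R)-4-bromo-9-(chloromethyl)-1-{[(4-methoxybenzyl)oxy]methyl}-5,5-dimethylspiro[5.5]undeca-1,9-dien-3-ol
Conditions: i-Bu2AlH, CH2Cl2, −78 °C
Reagents that add atoms: none
Why: 1,2-Reduction of the enone by the bulky aluminium hydride occurs from the equatorial direction, away from the axial C5 methyl group, giving the axial alcohol cis to the equatorial bromine (3S).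

**Step 13**
Reactants: 23 (3S,4R,6R)-4-bromo-9-(chloromethyl)-1-{[(4-methoxybenzyl)oxy]methyl}-5,5-dimethylspiro[5.5]undeca-1,9-dien-3-ol
Product: 24 {[(3S,4R,6R)-4-bromo-9-(chloromethyl)-1-{[(4-methoxybenzyl)oxy]methyl}-5,5-dimethylspiro[5.5]undeca-1,9-dien-3-yl]oxy}(tert-butyl)dimethylsilane
Conditions: TBSOTf, 2,6-lutidine, CH2Cl2, −78 → 0 °C
Reagents that add atoms: tert-butyldimethylsilyl trifluoromethanesulfonate, CC(C)(C)[Si](C)(C)OS(=O)(=O)C(F)(F)F
Why: Silylation of the hindered axial alcohol with the silyl triflate protects it for the later oxidation and Mitsunobu steps.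

**Step 14**
Reactants: 24 the silyl ether from step 13
Product: 25 (3S,4R,6R,9S,10R)-4-bromo-3-[(tert-butyldimethylsilyl)oxy]-9-(chloromethyl)-1-{[(4-methoxybenzyl)oxy]methyl}-5,5-dimethylspiro[5.5]undec-1-ene-9,10-diol
Conditions: OsO4 (2 mol%), NMO, acetone/H2O (4:1), 23 °C
Reagents that add atoms: OsO4, O=[Os](=O)(=O)=O; 4-methylmorpholine N-oxide, C[N+]1([O-])CCOCC1; water, O
Why: Upjohn dihydroxylation should attack the ring B alkene (the ring A alkene is shielded on both faces by the axial silyloxy group and the axial C7 arm) from the face opposite the axial C1 branch of ring A, just as 2-ene steroids are osmylated anti to the angular methyl group, giving the 9S,10R diol.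

**Step 15**
Reactants: 25 the diol from step 14
Product: 26 (3S,4R,6R,9S)-4-bromo-3-[(tert-butyldimethylsilyl)oxy]-9-(chloromethyl)-9-hydroxy-1-{[(4-methoxybenzyl)oxy]methyl}-5,5-dimethylspiro[5.5]undec-1-en-10-one
Conditions: (COCl)2, DMSO, CH2Cl2, −78 °C; Et3N, −78 → 0 °C
Reagents that add atoms: none
Why: Swern oxidation converts the secondary C10 alcohol into the ketone while the tertiary C9 alcohol cannot be oxidised, giving the alpha-hydroxy ketone.

**Step 16**
Reactants: 26 the hydroxy ketone from step 15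
Product: 27 (3S,4R,6R,9S)-4-bromo-3-[(tert-butyldimethylsilyl)oxy]-9-(chloromethyl)-9-hydroxy-1-(hydroxymethyl)-5,5-dimethylspiro[5.5]undec-1-en-10-one
Conditions: DDQ, CH2Cl2/pH 7 buffer (10:1), 0 °C
Reagents that add atoms: none
Why: Oxidative cleavage of the para-methoxybenzyl ether frees the primary allylic alcohol and leaves the silyl ether, the halides and the ketone untouched.

**Step 17**
Reactants: 27 the primary allylic alcohol from step 16
Product: 31 (3S,4R,6R,9S)-4-bromo-3-[(tert-butyldimethylsilyl)oxy]-9-(chloromethyl)-9-hydroxy-5,5-dimethyl-1-methylidenespiro[5.5]undecan-10-one, via sulfonylhydrazone adduct 28 (not isolated), via allyl sulfonylhydrazine 29 (not isolated), via allylic diazene 30 (not isolated)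
Conditions: IPNBSH (N'-isopropylidene-2-nitrobenzenesulfonohydrazide), PPh3, DEAD, THF, 0 → 23 °C; then CF3CH2OH/H2O (1:1), 23 °C
Reagents that add atoms: none
Why: Myers reductive 1,3-transposition: Mitsunobu displacement of the primary allylic alcohol, hydrazone hydrolysis and loss of sulfinate give a monoalkyl diazene whose retro-ene loss of N2 delivers hydrogen to C2 and moves the double bond to the exocyclic position, and the acetone-protected hydrazide cannot condense with the C10 ketone.

**Step 18**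
Reactants: 31 the silyl-protected target from step 17
Product: 32 (3S,4R,6R,9S)-4-bromo-9-(chloromethyl)-3,9-dihydroxy-5,5-dimethyl-1-methylidenespiro[5.5]undecan-10-one
Conditions: HF·pyridine, pyridine, THF, 0 → 23 °C
Reagents that add atoms: none
Why: Fluoride-mediated desilylation under buffered, non-basic conditions removes the silyl ether without turning the chlorohydrin or the cis-bromohydrin into epoxides.

**Compound list**
1 | dimedone (5,5-dimethylcyclohexane-1,3-dione) | CC1(C)CC(=O)CC(=O)C1 | starting material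
2 | 2-methylpropan-1-ol | CC(C)CO | starting material
3 | 3-isobutoxy-5,5-dimethylcyclohex-2-en-1-one | CC(C)COC1=CC(=O)CC(C)(C)C1 | intermediate
4 | ethyl formate | CCOC=O | starting material
5 | lithium 5-isobutoxy-3,3-dimethylcyclohexa-1,5-dien-1-olate (not isolated) | CC(C)COC1=CC(O[Li])=CC(C)(C)C1 | intermediate
6 | 4-isobutoxy-6,6-dimethyl-2-oxocyclohex-3-ene-1-carbaldehyde | CC(C)COC1=CC(=O)C(C=O)C(C)(C)C1 | intermediate
7 | methyl vinyl ketone (but-3-en-2-one) | CC(=O)C=C | starting material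
8 | rac-4-isobutoxy-6,6-dimethyl-2-oxo-1-(3-oxobutyl)cyclohex-3-ene-1-carbaldehyde | CC(C)COC1=CC(=O)C(C=O)(CCC(C)=O)C(C)(C)C1 | intermediate
9 | rac-3-isobutoxy-5,5-dimethylspiro[5.5]undeca-2,7-diene-1,9-dione | CC(C)COC1=CC(=O)C2(C=CC(=O)CC2)C(C)(C)C1 | intermediate
10 | 3-isobutoxy-5,5-dimethylspiro[5.5]undec-2-ene-1,9-dione | CC(C)COC1=CC(=O)C2(CCC(=O)CC2)C(C)(C)C1 | intermediate
11 | lithium (6S)-3-isobutoxy-5,5-dimethyl-1-oxospiro[5.5]undeca-2,9-dien-9-olate (not isolated) | O=C1C=C(OCC(C)C)CC(C)(C)[C@@]12CCC(O[Li])=CC2 | intermediate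
12 | (6S)-3-isobutoxy-5,5-dimethyl-1-oxospiro[5.5]undeca-2,9-dien-9-yl trifluoromethanesulfonate | O=C1C=C(OCC(C)C)CC(C)(C)[C@@]12CCC(OS(=O)(=O)C(F)(F)F)=CC2 | intermediate
13 | (tributylstannyl)methanol | CCCC[Sn](CCCC)(CCCC)CO | starting material
14 | (6S)-9-(hydroxymethyl)-3-isobutoxy-5,5-dimethylspiro[5.5]undeca-2,9-dien-1-one | O=C1C=C(OCC(C)C)CC(C)(C)[C@@]12CCC(CO)=CC2 | intermediate
15 | 4-methoxybenzyl chloride | COc1ccc(CCl)cc1 | starting material
16 | tributyl{[(4-methoxybenzyl)oxy]methyl}stannane | CCCC[Sn](CCCC)(CCCC)COCc1ccc(OC)cc1 | intermediate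
17 | (6S)-9-(hydroxymethyl)-3-isobutoxy-1-{[(4-methoxybenzyl)oxy]methyl}-5,5-dimethylspiro[5.5]undeca-2,9-dien-1-ol, C1 epimers (not isolated) | COc1ccc(COCC2(O)C=C(OCC(C)C)CC(C)(C)[C@@]23CCC(CO)=CC3)cc1 | intermediate
18 | (6S)-9-(hydroxymethyl)-1-{[(4-methoxybenzyl)oxy]methyl}-5,5-dimethylspiro[5.5]undeca-1,9-dien-3-one | COc1ccc(COCC2=CC(=O)CC(C)(C)[C@@]23CCC(CO)=CC3)cc1 | intermediate
19 | [(6S)-1-{[(4-methoxybenzyl)oxy]methyl}-5,5-dimethyl-3-oxospiro[5.5]undeca-1,9-dien-9-yl]methyl methanesulfonate (not isolated) | COc1ccc(COCC2=CC(=O)CC(C)(C)[C@@]23CCC(COS(C)(=O)=O)=CC3)cc1 | intermediate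
20 | (6S)-9-(chloromethyl)-1-{[(4-methoxybenzyl)oxy]methyl}-5,5-dimethylspiro[5.5]undeca-1,9-dien-3-one | COc1ccc(COCC2=CC(=O)CC(C)(C)[C@@]23CCC(CCl)=CC3)cc1 | intermediate
21 | lithium (6S)-9-(chloromethyl)-1-{[(4-methoxybenzyl)oxy]methyl}-5,5-dimethylspiro[5.5]undeca-1,3,9-trien-3-olate (not isolated) | COc1ccc(COCC2=CC(O[Li])=CC(C)(C)[C@@]23CCC(CCl)=CC3)cc1 | intermediate
22 | (4R,6R)-4-bromo-9-(chloromethyl)-1-{[(4-methoxybenzyl)oxy]methyl}-5,5-dimethylspiro[5.5]undeca-1,9-dien-3-one | COc1ccc(COCC2=CC(=O)[C@H](Br)C(C)(C)[C@@]23CCC(CCl)=CC3)cc1 | intermediate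
23 | (3S,4R,6R)-4-bromo-9-(chloromethyl)-1-{[(4-methoxybenzyl)oxy]methyl}-5,5-dimethylspiro[5.5]undeca-1,9-dien-3-ol | COc1ccc(COCC2=C[C@H](O)[C@H](Br)C(C)(C)[C@@]23CCC(CCl)=CC3)cc1 | intermediate
24 | {[(3S,4R,6R)-4-bromo-9-(chloromethyl)-1-{[(4-methoxybenzyl)oxy]methyl}-5,5-dimethylspiro[5.5]undeca-1,9-dien-3-yl]oxy}(tert-butyl)dimethylsilane | COc1ccc(COCC2=C[C@H](O[Si](C)(C)C(C)(C)C)[C@H](Br)C(C)(C)[C@@]23CCC(CCl)=CC3)cc1 | intermediate
25 | (3S,4R,6R,9S,10R)-4-bromo-3-[(tert-butyldimethylsilyl)oxy]-9-(chloromethyl)-1-{[(4-methoxybenzyl)oxy]methyl}-5,5-dimethylspiro[5.5]undec-1-ene-9,10-diol | COc1ccc(COCC2=C[C@H](O[Si](C)(C)C(C)(C)C)[C@H](Br)C(C)(C)[C@@]23CC[C@@](O)(CCl)[C@H](O)C3)cc1 | intermediate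
26 | (3S,4R,6R,9S)-4-bromo-3-[(tert-butyldimethylsilyl)oxy]-9-(chloromethyl)-9-hydroxy-1-{[(4-methoxybenzyl)oxy]methyl}-5,5-dimethylspiro[5.5]undec-1-en-10-one | COc1ccc(COCC2=C[C@H](O[Si](C)(C)C(C)(C)C)[C@H](Br)C(C)(C)[C@@]23CC[C@@](O)(CCl)C(=O)C3)cc1 | intermediate
27 | (3S,4R,6R,9S)-4-bromo-3-[(tert-butyldimethylsilyl)oxy]-9-(chloromethyl)-9-hydroxy-1-(hydroxymethyl)-5,5-dimethylspiro[5.5]undec-1-en-10-one | OCC1=C[C@H](O[Si](C)(C)C(C)(C)C)[C@H](Br)C(C)(C)[C@@]12CC[C@@](O)(CCl)C(=O)C2 | intermediate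
28 | N-allylated N'-isopropylidene-2-nitrobenzenesulfonohydrazide of 27 (not isolated) | CC(C)=NN(CC1=C[C@H](O[Si](C)(C)C(C)(C)C)[C@H](Br)C(C)(C)[C@@]12CC[C@@](O)(CCl)C(=O)C2)S(=O)(=O)c1ccccc1[N+](=O)[O-] | intermediate
29 | N-allyl-2-nitrobenzenesulfonohydrazide of 27 (not isolated) | NN(CC1=C[C@H](O[Si](C)(C)C(C)(C)C)[C@H](Br)C(C)(C)[C@@]12CC[C@@](O)(CCl)C(=O)C2)S(=O)(=O)c1ccccc1[N+](=O)[O-] | intermediate
30 | allylic monoalkyl diazene of 27 (not isolated) | N=NCC1=C[C@H](O[Si](C)(C)C(C)(C)C)[C@H](Br)C(C)(C)[C@@]12CC[C@@](O)(CCl)C(=O)C2 | intermediate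
31 | (3S,4R,6R,9S)-4-bromo-3-[(tert-butyldimethylsilyl)oxy]-9-(chloromethyl)-9-hydroxy-5,5-dimethyl-1-methylidenespiro[5.5]undecan-10-one | C=C1C[C@H](O[Si](C)(C)C(C)(C)C)[C@H](Br)C(C)(C)[C@@]12CC[C@@](O)(CCl)C(=O)C2 | intermediate
32 | (3S,4R,6R,9S)-4-bromo-9-(chloromethyl)-3,9-dihydroxy-5,5-dimethyl-1-methylidenespiro[5.5]undecan-10-one | C=C1C[C@H](O)[C@H](Br)C(C)(C)[C@@]12CC[C@@](O)(CCl)C(=O)C2 | target

**Totals and risks**
Total step count: 18. Longest linear sequence: 17 (steps 1–7 and 9–18; step 8 is a one-step side branch).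

Most likely to fail:

Step 6, the chiral-base desymmetrisation, may give too low an ee or the opposite sense. Fallback: set the spiro centre in the Michael reaction instead. Starting from 6 and 7, a cinchona-derived bifunctional squaramide catalyst gives the (1R)-keto aldehyde F1. Pyrrolidine/AcOH closes it to the (6S)-spiro enone F2. Conjugate reduction with LiBH(s-Bu)3 and trapping of the regiodefined enolate with PhNTf2 then gives 12, where the route is rejoined; steps 5 and 6 are skipped.

Step 11, the equilibration, may not favour the 4R bromide strongly enough. Fallback: separate and recycle instead of relying on thermodynamic control. From 20, make and isolate the trimethylsilyl dienol ether F3 (LiN(i-Pr)2, Me3SiCl), brominate it with NBS at −78 °C and reduce the crude bromoketones at once with i-Bu2AlH. The two cis-bromohydrins are separated on silica and 23 goes forward. The (3R,4S)-bromohydrin F4 is recycled by Dess–Martin oxidation to the (4S)-bromoketone F5, which is epimerised with i-Pr2NEt to 22. The route is rejoined at 23.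

Step 14, the osmylation, may also attack the ring A alkene or show poor face selectivity. Fallback: dihydroxylate one stage earlier, while ring A is still the electron-poor bromo enone. Compound 22 with OsO4/NMO gives the chlorodiol F6, which is protected as the acetonide F7 (2,2-dimethoxypropane, PPTS). Reduction with i-Bu2AlH gives the bromohydrin acetonide F8 and TBSOTf gives the silyl ether acetonide F9. 80% AcOH then removes the acetonide to give 25, where the route is rejoined.

**Further compounds**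
F1 | step 6 | (1R)-4-isobutoxy-6,6-dimethyl-2-oxo-1-(3-oxobutyl)cyclohex-3-ene-1-carbaldehyde | O=C1C=C(OCC(C)C)CC(C)(C)[C@@]1(C=O)CCC(C)=O
F2 | step 6 | (6S)-3-isobutoxy-5,5-dimethylspiro[5.5]undeca-2,10-diene-1,9-dione | O=C1C=C(OCC(C)C)CC(C)(C)[C@@]12CCC(=O)C=C2
F3 | step 11 | (6S)-9-(chloromethyl)-1-{[(4-methoxybenzyl)oxy]methyl}-5,5-dimethyl-3-[(trimethylsilyl)oxy]spiro[5.5]undeca-1,3,9-triene | COc1ccc(COCC2=CC(O[Si](C)(C)C)=CC(C)(C)[C@@]23CCC(CCl)=CC3)cc1
F4 | step 11 | (3R,4S,6R)-4-bromo-9-(chloromethyl)-1-{[(4-methoxybenzyl)oxy]methyl}-5,5-dimethylspiro[5.5]undeca-1,9-dien-3-ol | COc1ccc(COCC2=C[C@@H](O)[C@@H](Br)C(C)(C)[C@@]23CCC(CCl)=CC3)cc1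
F5 | step 11 | (4S,6R)-4-bromo-9-(chloromethyl)-1-{[(4-methoxybenzyl)oxy]methyl}-5,5-dimethylspiro[5.5]undeca-1,9-dien-3-one | COc1ccc(COCC2=CC(=O)[C@@H](Br)C(C)(C)[C@@]23CCC(CCl)=CC3)cc1
F6 | step 14 | (4R,6R,9S,10R)-4-bromo-9-(chloromethyl)-9,10-dihydroxy-1-{[(4-methoxybenzyl)oxy]methyl}-5,5-dimethylspiro[5.5]undec-1-en-3-one | COc1ccc(COCC2=CC(=O)[C@H](Br)C(C)(C)[C@@]23CC[C@@](O)(CCl)[C@H](O)C3)cc1
F7 | step 14 | 9,10-O-isopropylidene acetal (acetonide) of F6 | COc1ccc(COCC2=CC(=O)[C@H](Br)C(C)(C)[C@@]23CC[C@]4(CCl)OC(C)(C)O[C@@H]4C3)cc1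
F8 | step 14 | (3S,4R,6R,9S,10R)-3-alcohol from reduction of F7 | COc1ccc(COCC2=C[C@H](O)[C@H](Br)C(C)(C)[C@@]23CC[C@]4(CCl)OC(C)(C)O[C@@H]4C3)cc1
F9 | step 14 | 3-O-tert-butyldimethylsilyl ether of F8 | COc1ccc(COCC2=C[C@H](O[Si](C)(C)C(C)(C)C)[C@H](Br)C(C)(C)[C@@]23CC[C@]4(CCl)OC(C)(C)O[C@@H]4C3)cc1
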